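The target is an (R)-malate monoester and a γ-lactone diacid (a 5-oxooxolane-2-carboxylic acid bearing an α-CH(CO2H) carbon) joined by an unbranched decamethylene chain, C1 at the ester oxygen to C10 at that CH. The route cuts the chain at its unfunctionalised centre, C6–C7, far from every polar group. Ruthenium-catalysed cross-metathesis of two terminal alkenes of similar size, hept-6-enyl hydrogen (R)-malate and the pent-4-enyl lactone diacid, forms this bond as C6=C7 without protecting groups; hydrogenation then erases the alkene. Both lactone stereocentres come from one Evans titanium aldol of a hept-6-enoyl imide with dimethyl 2-oxoglutarate.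

Key step: step 5

Remark: alkene 17 is expected as an E/Z mixture and is written without double-bond geometry, which step 6 removes.

Step 1
Reactants: 1 (R)-malic acid; 2 hept-6-en-1-ol
Product: 5 (3R)-4-(hept-6-en-1-yloxy)-3-hydroxy-4-oxobutanoic acid (1-hept-6-enyl hydrogen (R)-malate), via trifluoroacetoxysuccinic anhydride 3 (not isolated), via O-trifluoroacetyl monoester 4 (not isolated)
Conditions: TFAA, 0 °C → rt, then evaporation; 2, THF, 0 °C → rt; H2O, rt
Reagents that add atoms: none
Why: Regioselective alcoholysis of an O-acylmalic anhydride: TFAA gives the O-trifluoroacetyl cyclic anhydride, the primary alcohol should open it at the more electrophilic carbonyl next to the acyloxy-bearing carbon, and the labile trifluoroacetate is lost in water, so the C1 ester with free hydroxyl and free C4 acid results with the (R)-centre untouched.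

Step 2
Reactants: 6 hept-6-enoic acid; 7 4-benzyloxazolidin-2-one (of the handedness that delivers the drawn configuration in step 3)
Product: 9 4-benzyl-3-(hept-6-enoyl)oxazolidin-2-one, via mixed pivalic anhydride 8 (not isolated)
Conditions: PivCl, Et3N, THF, −20 °C; then LiCl, 7, −20 °C → rt
Reagents that add atoms: none
Why: Mixed-anhydride N-acylation of the Evans oxazolidinone (pivaloyl chloride/LiCl protocol), in which the unhindered heptenoyl carbonyl of 8 is attacked selectively and no stereocentre is affected.

Step 3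
Reactants: 9 4-benzyl-3-(hept-6-enoyl)oxazolidin-2-one; 10 dimethyl 2-oxoglutarate
Product: 13 methyl (2R)-2-[(2S)-1-(4-benzyl-2-oxooxazolidin-3-yl)-1-oxohept-6-en-2-yl]-5-oxooxolane-2-carboxylate, via chlorotitanium Z-enolate 11 (not isolated), via open hydroxy diester 12 (not isolated)
Conditions: TiCl4, i-Pr2NEt, CH2Cl2, 0 °C; NMP; 10, −78 → −20 °C; aq. NH4Cl; TsOH·H2O (cat.), CH2Cl2, rt
Reagents that add atoms: none
Why: Evans-type titanium aldol addition to an activated ketone followed by lactonisation: Z-enolate 11 should react through a closed Zimmerman–Traxler chair on the face opposite the benzyl group of the dipole-opposed auxiliary, whose hand is chosen to set the CH centre as S, and the keto ester should place its CH2CH2CO2Me arm pseudo-equatorial and the smaller, titanium-coordinating CO2Me group pseudo-axial, which sets the carbinol centre as R; closure of the aldolate (or of 12 under TsOH) onto the γ-ester gives the five-membered lactone and blocks retro-aldol cleavage.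

Step 4
Reactants: 13 methyl (2R)-2-[(2S)-1-(4-benzyl-2-oxooxazolidin-3-yl)-1-oxohept-6-en-2-yl]-5-oxooxolane-2-carboxylate
Product: 16 (2R)-2-[(1S)-1-carboxyhex-5-en-1-yl]-5-oxooxolane-2-carboxylic acid, via peroxy acid 14 (not isolated), via seco triacid 15 (not isolated)
Conditions: LiOH, H2O2, THF/H2O, 0 °C; aq. Na2SO3; LiOH (excess), rt; 2 M HCl to pH 1, 40 °C
Reagents that add atoms: hydrogen peroxide, OO; lithium hydroxide, [Li+].[OH-]
Why: Evans hydroperoxide cleavage of the imide, then saponification and acid relactonisation: HOO− attacks the exocyclic imide carbonyl to give 14, sulfite reduces it, hydroxide hydrolyses the methyl ester and opens the lactone to the tricarboxylate of 15, and at pH 1 the tertiary hydroxyl recloses the γ-lactone; the CH centre is α to a carboxylate in the basic stage and the carbinol centre is quaternary, so neither should be scrambled.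

Step 5
Reactants: 16 (2R)-2-[(1S)-1-carboxyhex-5-en-1-yl]-5-oxooxolane-2-carboxylic acid; 5 (3R)-4-(hept-6-en-1-yloxy)-3-hydroxy-4-oxobutanoic acid
Product: 17 (2R)-2-[(1S)-1-carboxy-11-{[(2R)-3-carboxy-2-hydroxypropanoyl]oxy}undec-5-en-1-yl]-5-oxooxolane-2-carboxylic acid (E/Z mixture)
Conditions: Hoveyda–Grubbs II (5 mol%), 5 (3 equiv), 1,4-benzoquinone (10 mol%), CH2Cl2/THF, 40 °C, Ar sparge
Reagents that add atoms: none
Why: Chauvin mechanism: the catalyst forms Ru alkylidenes of both terminal alkenes, which combine through ruthenacyclobutanes and release ethylene, so that the internal alkene carbon C6 of 5 and the internal alkene carbon C7 of 16 become joined as C6=C7. The closest known reaction type is cross-metathesis of two unhindered monosubstituted (type I) olefins with a second-generation Ru catalyst, which tolerates free carboxylic acids, alcohols, esters and lactones. No ring is closed and no stereocentre is made; the E/Z mixture is of no consequence because step 6 saturates the bond, and the three existing stereocentres are remote and untouched. The selectivity needed is hetero- over homo-coupling and the absence of double-bond migration, which would give chain-shortened homologues. Both alkenes sit at least four carbons from any polar group, so the distribution is statistical; three equivalents of 5, made in one step, should drive most of 16 into 17 while the homodimers stay metathesis-active, and the free CO2H groups together with benzoquinone should suppress Ru–H isomerisation. Neither partner contains another C=C, so no chemoselectivity problem arises.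

Step 6
Reactants: 17 (2R)-2-[(1S)-1-carboxy-11-{[(2R)-3-carboxy-2-hydroxypropanoyl]oxy}undec-5-en-1-yl]-5-oxooxolane-2-carboxylic acid
Product: 18 (2R)-2-[(1S)-1-carboxy-11-{[(2R)-3-carboxy-2-hydroxypropanoyl]oxy}undecyl]-5-oxooxolane-2-carboxylic acid (CNP0457473.1)
Conditions: H2 (1 atm), 10% Pd/C, EtOAc, rt
Reagents that add atoms: none
Why: Heterogeneous catalytic hydrogenation saturates the isolated disubstituted alkene, so both geometric isomers converge on the target, while the lactone, the ester, the acids and the three stereocentres are inert to H2/Pd.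

Compound list
1 | (R)-malic acid | O=C(O)C[C@@H](O)C(=O)O | starting material
2 | hept-6-en-1-ol | OCCCCCC=C | starting material
3 | (3R)-2,5-dioxooxolan-3-yl trifluoroacetate (O-trifluoroacetylmalic anhydride) | O=C1C[C@@H](OC(=O)C(F)(F)F)C(=O)O1 | intermediate
4 | (3R)-4-(hept-6-en-1-yloxy)-4-oxo-3-(trifluoroacetoxy)butanoic acid | O=C(O)C[C@@H](OC(=O)C(F)(F)F)C(=O)OCCCCCC=C | intermediate
5 | (3R)-4-(hept-6-en-1-yloxy)-3-hydroxy-4-oxobutanoic acid | O=C(O)C[C@@H](O)C(=O)OCCCCCC=C | intermediate
6 | hept-6-enoic acid | C=CCCCCC(=O)O | starting material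
7 | 4-benzyloxazolidin-2-one (one enantiomer; the SMILES omit its stereocentre here and in 9, 11–13, F9 and F10) | O=C1NC(Cc2ccccc2)CO1 | starting material
8 | hept-6-enoic pivalic anhydride | C=CCCCCC(=O)OC(=O)C(C)(C)C | intermediate
9 | 4-benzyl-3-(hept-6-enoyl)oxazolidin-2-one | C=CCCCCC(=O)N1C(Cc2ccccc2)COC1=O | intermediate
10 | dimethyl 2-oxoglutarate | COC(=O)CCC(=O)C(=O)OC | starting material
11 | (Z)-trichlorotitanium enolate of 9 | C=CCCC/C=C(\O[Ti](Cl)(Cl)Cl)N1C(Cc2ccccc2)COC1=O | intermediate
12 | dimethyl (2R)-2-[(2S)-1-(4-benzyl-2-oxooxazolidin-3-yl)-1-oxohept-6-en-2-yl]-2-hydroxypentanedioate | C=CCCC[C@H](C(=O)N2C(Cc3ccccc3)COC2=O)[C@@](O)(C(=O)OC)CCC(=O)OC | intermediate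
13 | methyl (2R)-2-[(2S)-1-(4-benzyl-2-oxooxazolidin-3-yl)-1-oxohept-6-en-2-yl]-5-oxooxolane-2-carboxylate | C=CCCC[C@H](C(=O)N2C(Cc3ccccc3)COC2=O)[C@@]1(C(=O)OC)CCC(=O)O1 | intermediate
14 | (2S)-2-[(2R)-2-(methoxycarbonyl)-5-oxooxolan-2-yl]hept-6-eneperoxoic acid | C=CCCC[C@H](C(=O)OO)[C@@]1(C(=O)OC)CCC(=O)O1 | intermediate
15 | (3R,4S)-3-hydroxynon-8-ene-1,3,4-tricarboxylic acid (formed as its trilithium salt) | C=CCCC[C@H](C(=O)O)[C@@](O)(C(=O)O)CCC(=O)O | intermediate
16 | (2R)-2-[(1S)-1-carboxyhex-5-en-1-yl]-5-oxooxolane-2-carboxylic acid | C=CCCC[C@H](C(=O)O)[C@@]1(C(=O)O)CCC(=O)O1 | intermediate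
17 | (2R)-2-[(1S)-1-carboxy-11-{[(2R)-3-carboxy-2-hydroxypropanoyl]oxy}undec-5-en-1-yl]-5-oxooxolane-2-carboxylic acid (E/Z) | O=C(O)C[C@@H](O)C(=O)OCCCCCC=CCCC[C@H](C(=O)O)[C@@]1(C(=O)O)CCC(=O)O1 | intermediate
18 | (2R)-2-[(1S)-1-carboxy-11-{[(2R)-3-carboxy-2-hydroxypropanoyl]oxy}undecyl]-5-oxooxolane-2-carboxylic acid | O=C(O)C[C@@H](O)C(=O)OCCCCCCCCCC[C@H](C(=O)O)[C@@]1(C(=O)O)CCC(=O)O1 | target

Total step count: 6. Longest linear sequence: 5 steps (steps 2, 3, 4, 5, 6).

Steps most likely to fail

1. Step 3. The two ketone faces may be poorly discriminated if the CO2Me and CH2CH2CO2Me groups exchange pseudo-axial and pseudo-equatorial positions in the chair, which would erode the configuration at the carbinol centre; enolisation and self-condensation of the keto ester may also compete. Fallback (sets out from 1, returns at 16): 1 is esterified (i-PrOH, cat. H2SO4, reflux) to diisopropyl (R)-malate F1. Fráter–Seebach alkylation of its dilithium alkoxide-enolate (LiHMDS, 2.2 equiv, THF, −78 → −20 °C; 5-iodopent-1-ene) should give the anti product, diisopropyl (2R,3S)-2-hydroxy-3-(pent-4-en-1-yl)succinate F2. Saponification (KOH, aq. EtOH; H3O+) should give (2R,3S)-2-hydroxy-3-(pent-4-en-1-yl)succinic acid F3, and acetalisation with pivalaldehyde (cat. TsOH/H2SO4, pentane, water removal) the cis-dioxolanone (2S)-2-[(2R,4R)-2-tert-butyl-5-oxo-1,3-dioxolan-4-yl]hept-6-enoic acid F4. Its dianion (LiHMDS, 2.1 equiv, THF, −78 °C) should add to tert-butyl acrylate on the face anti to the tert-butyl group (self-regeneration of the stereocentre, overall retention) to give (2S)-2-[(2R,4R)-4-(3-tert-butoxy-3-oxopropyl)-2-tert-butyl-5-oxo-1,3-dioxolan-4-yl]hept-6-enoic acid F5. Aqueous TFA at 50 °C should then remove the acetal and the tert-butyl ester and close the lactone to 16.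

2. Step 5. Statistical homodimerisation may consume 16, double-bond migration before metathesis may give chain-shortened homologues, and the polar acids may be hard to separate. Fallback (sets out from 16 and 3, returns at 17): ozonolysis of 16 (O3, CH2Cl2/MeOH, −78 °C; Me2S) should give (2R)-2-[(1S)-1-carboxy-5-oxopentyl]-5-oxooxolane-2-carboxylic acid F6. Anhydride 3, made from 1 as in step 1, is opened with commercial (6-hydroxyhexyl)triphenylphosphonium bromide to give the O-trifluoroacetyl phosphonium ester F7 (not isolated), and water then frees [6-{[(2R)-3-carboxy-2-hydroxypropanoyl]oxy}hexyl]triphenylphosphonium bromide F8. The ylide from F8 (NaHMDS, 3 equiv per F8, THF, −78 → 0 °C) is used in excess so that it also neutralises the two CO2H groups of F6, as in Wittig reactions of ω-carboxyalkyl ylides. Its condensation with F6 should give 17, mainly Z, which is hydrogenated as in step 6.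

3. Step 4. The lactone may open before the hindered imide is cleaved, exposing a tertiary aldolate next to the intact imide to retro-aldol cleavage; slow exocyclic attack may also allow endocyclic opening of the oxazolidinone. Fallback (sets out from 9, returns at 16): enolate 11 of the appropriate hand is added to commercial di-tert-butyl 2-oxoglutarate to give di-tert-butyl (2R)-2-[(2S)-1-(4-benzyl-2-oxooxazolidin-3-yl)-1-oxohept-6-en-2-yl]-2-hydroxypentanedioate F9, which should not lactonise under the reaction conditions. TFA (CH2Cl2, rt) should cleave both tert-butyl esters and close the lactone to (2R)-2-[(2S)-1-(4-benzyl-2-oxooxazolidin-3-yl)-1-oxohept-6-en-2-yl]-5-oxooxolane-2-carboxylic acid F10. A short LiOH/H2O2 treatment at 0 °C, Na2SO3 and acidification should then give 16 without any prolonged saponification stage.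

Further compounds
F1 | step 3 | diisopropyl (R)-malate | CC(C)OC(=O)C[C@@H](O)C(=O)OC(C)C
F2 | step 3 | diisopropyl (2R,3S)-2-hydroxy-3-(pent-4-en-1-yl)succinate | C=CCCC[C@H](C(=O)OC(C)C)[C@@H](O)C(=O)OC(C)C
F3 | step 3 | (2R,3S)-2-hydroxy-3-(pent-4-en-1-yl)succinic acid | C=CCCC[C@H](C(=O)O)[C@@H](O)C(=O)O
F4 | step 3 | (2S)-2-[(2R,4R)-2-tert-butyl-5-oxo-1,3-dioxolan-4-yl]hept-6-enoic acid | C=CCCC[C@H](C(=O)O)[C@@H]1C(=O)O[C@H](C(C)(C)C)O1
F5 | step 3 | (2S)-2-[(2R,4R)-4-(3-tert-butoxy-3-oxopropyl)-2-tert-butyl-5-oxo-1,3-dioxolan-4-yl]hept-6-enoic acid | C=CCCC[C@H](C(=O)O)[C@]1(CCC(=O)OC(C)(C)C)C(=O)O[C@H](C(C)(C)C)O1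
F6 | step 5 | (2R)-2-[(1S)-1-carboxy-5-oxopentyl]-5-oxooxolane-2-carboxylic acid | O=CCCC[C@H](C(=O)O)[C@@]1(C(=O)O)CCC(=O)O1
F7 | step 5 | [6-{[(2R)-3-carboxy-2-(trifluoroacetoxy)propanoyl]oxy}hexyl]triphenylphosphonium bromide | O=C(O)C[C@@H](OC(=O)C(F)(F)F)C(=O)OCCCCCC[P+](c1ccccc1)(c1ccccc1)c1ccccc1.[Br-]
F8 | step 5 | [6-{[(2R)-3-carboxy-2-hydroxypropanoyl]oxy}hexyl]triphenylphosphonium bromide | O=C(O)C[C@@H](O)C(=O)OCCCCCC[P+](c1ccccc1)(c1ccccc1)c1ccccc1.[Br-]
F9 | step 4 | di-tert-butyl (2R)-2-[(2S)-1-(4-benzyl-2-oxooxazolidin-3-yl)-1-oxohept-6-en-2-yl]-2-hydroxypentanedioate | C=CCCC[C@H](C(=O)N2C(Cc3ccccc3)COC2=O)[C@@](O)(C(=O)OC(C)(C)C)CCC(=O)OC(C)(C)C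
F10 | step 4 | (2R)-2-[(2S)-1-(4-benzyl-2-oxooxazolidin-3-yl)-1-oxohept-6-en-2-yl]-5-oxooxolane-2-carboxylic acid | C=CCCC[C@H](C(=O)N2C(Cc3ccccc3)COC2=O)[C@@]1(C(=O)O)CCC(=O)O1
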